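**Retrosynthetic overview**

1. Last bonds cut: the two methoxymethyl (MOM) ethers, then the enone Cα=Cβ bond, which joins a ring-A methyl ketone to the ring-B aldehyde 13 (Claisen–Schmidt condensation).
2. The 2H-pyran ring (O1–C2(CH3)2–C3H=C4H fused to ring A) is not closed directly. It is traced back to the seven-membered ring of the 3-methyl-2,5-dihydro-1-benzoxepine 9 and formed from it by ring contraction, in the same flask as the fragment union.
3. Enabling feature: in the oxepine ring the C5 methylene is benzylic to ring A and allylic to C3=C4, and stands 1,4 to the allylic ether bond O1–C2, whose oxygen is para to the ring-A ketone. Base-induced 1,4-elimination therefore opens the ring to a (Z)-dienylphenoxide (cis geometry inherited from the ring); hydrogen shift and oxa-6π closure then form O1–C3, and the expelled ring carbon C2 becomes the second methyl group.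
4. The oxepine comes from ring-closing metathesis of a C3-allyl/O4-methallyl pair on 2,4-dihydroxyacetophenone (allyl placed by aromatic Claisen rearrangement). The ring-B prenyl group comes from ortho C-alkylation of 4-hydroxybenzaldehyde.
5. Order of ring formation: rings A and B are bought; oxepine ring (step 5); pyran ring from the oxepine ring (step 8).

Key step: step 8

Remark: the target has no stereocentre; the E enone double bond is its only stereochemical element.

**Route**

Step 1
Reactants: 1 2,4-dihydroxyacetophenone; 2 allyl bromide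
Product: 3 1-[2-hydroxy-4-(prop-2-en-1-yloxy)phenyl]ethan-1-one
Conditions: K2CO3, acetone, 56 °C
Reagents that add atoms: allyl bromide, C=CCBr
Why: Williamson ether synthesis should alkylate only the 4-OH, because the 2-OH is hydrogen-bonded to the ketone and far less nucleophilic.

Step 2
Reactants: 3 1-[2-hydroxy-4-(prop-2-en-1-yloxy)phenyl]ethan-1-one
Product: 4 1-[2,4-dihydroxy-3-(prop-2-en-1-yl)phenyl]ethan-1-one
Conditions: N,N-diethylaniline, 200 °C
Reagents that add atoms: none
Why: Aromatic Claisen rearrangement ([3,3]-sigmatropic shift, then tautomerisation) should deliver the allyl group mainly to C3, between the two oxygens, because the chelated ketone localises double-bond character in the C3–C4 bond.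

Step 3
Reactants: 4 1-[2,4-dihydroxy-3-(prop-2-en-1-yl)phenyl]ethan-1-one; 5 3-chloro-2-methylprop-1-ene
Product: 6 1-{2-hydroxy-4-[(2-methylprop-2-en-1-yl)oxy]-3-(prop-2-en-1-yl)phenyl}ethan-1-one
Conditions: K2CO3, KI (cat.), acetone, 56 °C
Reagents that add atoms: 3-chloro-2-methylprop-1-ene, CC(=C)CCl
Why: Williamson ether synthesis (iodide-catalysed) should again take place only at the non-chelated 4-OH.

Step 4
Reactants: 6 1-{2-hydroxy-4-[(2-methylprop-2-en-1-yl)oxy]-3-(prop-2-en-1-yl)phenyl}ethan-1-one; 7 chloromethyl methyl ether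
Product: 8 1-{2-(methoxymethoxy)-4-[(2-methylprop-2-en-1-yl)oxy]-3-(prop-2-en-1-yl)phenyl}ethan-1-one
Conditions: NaH (1.05 equiv), DMF, 0 °C; then MOMCl, 0 to 25 °C
Reagents that add atoms: chloromethyl methyl ether, COCCl
Why: Deprotonation of the remaining chelated phenol (far more acidic than the methyl ketone) and O-alkylation with the chloromethyl ether (Williamson-type acetal formation) mask O2, so that it can neither hamper the carbanion chemistry of step 8 nor compete in the ring closure there.

Step 5
Reactants: 8 1-{2-(methoxymethoxy)-4-[(2-methylprop-2-en-1-yl)oxy]-3-(prop-2-en-1-yl)phenyl}ethan-1-one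
Product: 9 1-[6-(methoxymethoxy)-3-methyl-2,5-dihydro-1-benzoxepin-7-yl]ethan-1-one
Conditions: second-generation Grubbs catalyst RuCl2(=CHPh)(PCy3)(H2IMes) (5 mol %), CH2Cl2, 40 °C
Reagents that add atoms: none
Why: Ring-closing olefin metathesis should join the allyl and methallyl alkenes with loss of ethene, a seven-membered ring with a trisubstituted endocyclic alkene being within reach of this catalyst.

Step 6
Reactants: 10 4-hydroxybenzaldehyde; 11 1-bromo-3-methylbut-2-ene
Product: 12 4-hydroxy-3-(3-methylbut-2-en-1-yl)benzaldehyde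
Conditions: KOH (aq, 10 %), 25 °C; then dilute HCl
Reagents that add atoms: 1-bromo-3-methylbut-2-ene, CC(C)=CCBr
Why: C-Alkylation of the ambident phenoxide in water (hydrogen bonding shields the oxygen) should place the prenyl group at the ortho carbon, the para position being blocked by the formyl group.

Step 7
Reactants: 12 4-hydroxy-3-(3-methylbut-2-en-1-yl)benzaldehyde; 7 chloromethyl methyl ether
Product: 13 4-(methoxymethoxy)-3-(3-methylbut-2-en-1-yl)benzaldehyde
Conditions: MOMCl, K2CO3, acetone, 25 °C
Reagents that add atoms: chloromethyl methyl ether, COCCl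
Why: Williamson-type protection of the phenol as its MOM ether keeps the aldehyde electrophilic under the basic conditions of step 8 (a para-phenoxide would deactivate it).

Step 8
Reactants: 9 1-[6-(methoxymethoxy)-3-methyl-2,5-dihydro-1-benzoxepin-7-yl]ethan-1-one; 13 4-(methoxymethoxy)-3-(3-methylbut-2-en-1-yl)benzaldehyde
Product: 17 (2E)-1-[5-(methoxymethoxy)-2,2-dimethyl-2H-chromen-6-yl]-3-[4-(methoxymethoxy)-3-(3-methylbut-2-en-1-yl)phenyl]prop-2-en-1-one, via ring-opened (Z)-dienylphenoxide 14 (not isolated), via dienylphenol chalcone 15 (not isolated), via o-quinone methide 16 (not isolated)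
Conditions: KOtBu (2.5 equiv), DMSO, 25 °C, argon; then 13, THF–t-BuOH, 0 to 25 °C; then AcOH, 40 °C
Reagents that add atoms: aldehyde 13, CC(C)=CCc1cc(C=O)ccc1OCOC
Why: Proposed new method: KOtBu first converts the methyl ketone of 9 into its enolate and then removes a proton from C5 of the oxepine (benzylic to ring A, allylic to C3=C4); the allyl anion expels the phenoxide oxygen O1 from C2 in a 1,4-elimination, so the seven-membered ring opens to the (Z)-dienylphenoxide 14, its cis geometry fixed by the former ring. The ketone enolate then condenses with aldehyde 13 (aldol addition and E1cB loss of water, Claisen–Schmidt condensation) to give 15. On acidification the free phenol passes its hydrogen to the terminal diene carbon ([1,7]-hydrogen shift or its acid-catalysed equivalent), which turns the former ring carbon C2 into the second methyl group, and the o-quinone methide 16 closes by thermal oxa-6π electrocyclisation (six-electron disrotatory closure forming the O1–C(CH3)2 bond) to the 2H-pyran ring, one atom smaller than the ring it came from. The closest known reaction types are the base-induced isomerisation of dihydro-1-benzoxepines to 2-methyl-2H-chromenes through o-butadienylphenoxides, the base-induced 1,4-elimination of allylic ethers, the cyclisation of (Z)-2-(buta-1,3-dienyl)phenols to 2H-chromenes and the Claisen–Schmidt condensation; new is their merger in one flask on an acyl-substituted substrate. No stereocentre is created, and the E enone is set under thermodynamic control in the reversible E1cB dehydration. The step needs deprotonation at C5 rather than at the O–CH2 group (secured by the double benzylic/allylic activation of C5), closure onto O1 only (secured by the MOM group on the neighbouring oxygen) and an intact prenyl group (secured by limiting KOtBu and buffering with t-BuOH before 13 is added).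

Step 9
Reactants: 17 (2E)-1-[5-(methoxymethoxy)-2,2-dimethyl-2H-chromen-6-yl]-3-[4-(methoxymethoxy)-3-(3-methylbut-2-en-1-yl)phenyl]prop-2-en-1-one
Product: 18 paratocarpin B
Conditions: HCl (3 M aq, cat.), MeOH, 40 °C
Reagents that add atoms: none
Why: Acid-catalysed acetal exchange with methanol should remove both MOM groups (the one ortho to the ketone with carbonyl assistance) under conditions mild enough for the chromene, the enone and the prenyl group.

**Compound list**

1 | 2,4-dihydroxyacetophenone | CC(=O)c1ccc(O)cc1O | starting material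
2 | allyl bromide | C=CCBr | starting material
3 | 1-[2-hydroxy-4-(prop-2-en-1-yloxy)phenyl]ethan-1-one | CC(=O)c1ccc(OCC=C)cc1O | intermediate
4 | 1-[2,4-dihydroxy-3-(prop-2-en-1-yl)phenyl]ethan-1-one | CC(=O)c1ccc(O)c(CC=C)c1O | intermediate
5 | 3-chloro-2-methylprop-1-ene | CC(=C)CCl | starting material
6 | 1-{2-hydroxy-4-[(2-methylprop-2-en-1-yl)oxy]-3-(prop-2-en-1-yl)phenyl}ethan-1-one | CC(=O)c1ccc(OCC(C)=C)c(CC=C)c1O | intermediate
7 | chloromethyl methyl ether | COCCl | starting material
8 | 1-{2-(methoxymethoxy)-4-[(2-methylprop-2-en-1-yl)oxy]-3-(prop-2-en-1-yl)phenyl}ethan-1-one | CC(=O)c1ccc(OCC(C)=C)c(CC=C)c1OCOC | intermediate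
9 | 1-[6-(methoxymethoxy)-3-methyl-2,5-dihydro-1-benzoxepin-7-yl]ethan-1-one | CC(=O)c1ccc2OCC(C)=CCc2c1OCOC | intermediate
10 | 4-hydroxybenzaldehyde | O=Cc1ccc(O)cc1 | starting material
11 | 1-bromo-3-methylbut-2-ene | CC(C)=CCBr | starting material
12 | 4-hydroxy-3-(3-methylbut-2-en-1-yl)benzaldehyde | CC(C)=CCc1cc(C=O)ccc1O | intermediate
13 | 4-(methoxymethoxy)-3-(3-methylbut-2-en-1-yl)benzaldehyde | CC(C)=CCc1cc(C=O)ccc1OCOC | intermediate
14 | 1-{4-hydroxy-2-(methoxymethoxy)-3-[(1Z)-3-methylbuta-1,3-dien-1-yl]phenyl}ethan-1-one (in the flask as its dipotassium phenoxide enolate, not isolated) | CC(=O)c1ccc(O)c(/C=C\C(C)=C)c1OCOC | intermediate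
15 | (2E)-1-{4-hydroxy-2-(methoxymethoxy)-3-[(1Z)-3-methylbuta-1,3-dien-1-yl]phenyl}-3-[4-(methoxymethoxy)-3-(3-methylbut-2-en-1-yl)phenyl]prop-2-en-1-one (in the flask as its potassium phenoxide, not isolated) | CC(C)=CCc1cc(/C=C/C(=O)c2ccc(O)c(/C=C\C(C)=C)c2OCOC)ccc1OCOC | intermediate
16 | 3-(methoxymethoxy)-4-{(2E)-3-[4-(methoxymethoxy)-3-(3-methylbut-2-en-1-yl)phenyl]prop-2-enoyl}-2-(3-methylbut-2-en-1-ylidene)cyclohexa-3,5-dien-1-one (o-quinone methide, not isolated) | CC(C)=CCc1cc(/C=C/C(=O)C2=C(OCOC)/C(=C/C=C(C)C)C(=O)C=C2)ccc1OCOC | intermediate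
17 | (2E)-1-[5-(methoxymethoxy)-2,2-dimethyl-2H-chromen-6-yl]-3-[4-(methoxymethoxy)-3-(3-methylbut-2-en-1-yl)phenyl]prop-2-en-1-one | CC(C)=CCc1cc(/C=C/C(=O)c2ccc3c(c2OCOC)C=CC(C)(C)O3)ccc1OCOC | intermediate
18 | paratocarpin B, (2E)-1-(5-hydroxy-2,2-dimethyl-2H-chromen-6-yl)-3-[4-hydroxy-3-(3-methylbut-2-en-1-yl)phenyl]prop-2-en-1-one | CC(C)=CCc1cc(/C=C/C(=O)c2ccc3c(c2O)C=CC(C)(C)O3)ccc1O | target

**Step count and risks**

Total steps: 9. Longest linear sequence: 7 steps (steps 1, 2, 3, 4, 5, 8 and 9, from 2,4-dihydroxyacetophenone).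

Step 8 (proposed new method). The one-flask sequence may lose chemoselectivity: the strong base may move the prenyl double bond of 13 into conjugation with ring B, alkoxide or dimsyl anion may add to the newly formed enone, or the ring-opened diene may isomerise to the E form, which can no longer undergo the hydrogen shift. The fallback sets out from 9 and comes back at 17, using two separate operations of known type. Compound 9 alone would be treated with KOtBu in DMSO at 25 °C and then acidified with AcOH at 40 °C (base-induced ring contraction of a dihydro-1-benzoxepine), with pyridinium p-toluenesulfonate in toluene at 60 °C added if E-diene remains, to close it through the allyl cation. This should give 1-[5-(methoxymethoxy)-2,2-dimethyl-2H-chromen-6-yl]ethan-1-one F1, which is isolated. A classical Claisen–Schmidt condensation of F1 with 13 (KOH, EtOH–H2O, 25 °C) should then give 17, so that the prenyl aldehyde never meets KOtBu in DMSO.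

Step 6. O-Alkylation and double alkylation may outrun ortho C-alkylation, so that little of the mono-C-prenylated phenol is obtained. The fallback sets out from 10 and comes back at 12, delivering the prenyl group intramolecularly. O-Alkylation of 10 with 3-chloro-3-methylbut-1-yne (K2CO3, KI, CuI cat., acetone, 56 °C) should give 4-[(2-methylbut-3-yn-2-yl)oxy]benzaldehyde F2. Semihydrogenation (H2, Lindlar catalyst, Pd on CaCO3 poisoned with Pb(OAc)2, quinoline, EtOAc, 25 °C) should give 4-[(2-methylbut-3-en-2-yl)oxy]benzaldehyde F3. Aromatic Claisen rearrangement of F3 (N,N-diethylaniline, 180 °C) should place the prenyl group on the ortho carbon and give 12.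

Step 9. Under protic acid the ring-B phenol, once freed, may add to its own prenyl double bond (chroman formation), and the 2'-hydroxychalcone may cyclise to the flavanone. The fallback sets out from 6 and 12 and comes back at 18, replacing acid-labile MOM by fluoride-labile 2-(trimethylsilyl)ethoxymethyl (SEM) ethers.
- Compound 6 with SEMCl (NaH, DMF, 0 °C) should give 1-{4-[(2-methylprop-2-en-1-yl)oxy]-3-(prop-2-en-1-yl)-2-{[2-(trimethylsilyl)ethoxy]methoxy}phenyl}ethan-1-one F4.
- Ring-closing metathesis as in step 5 should give 1-(3-methyl-6-{[2-(trimethylsilyl)ethoxy]methoxy}-2,5-dihydro-1-benzoxepin-7-yl)ethan-1-one F5.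
- Compound 12 with SEMCl (K2CO3, acetone, 25 °C) should give 3-(3-methylbut-2-en-1-yl)-4-{[2-(trimethylsilyl)ethoxy]methoxy}benzaldehyde F6.
- F5 and F6 under the conditions of step 8 should give (2E)-1-(2,2-dimethyl-5-{[2-(trimethylsilyl)ethoxy]methoxy}-2H-chromen-6-yl)-3-[3-(3-methylbut-2-en-1-yl)-4-{[2-(trimethylsilyl)ethoxy]methoxy}phenyl]prop-2-en-1-one F7.
- Bu4NF in DMPU at 60 °C, followed by neutral work-up, should give 18 without any acid.

**Further compounds**

F1 | step 8 | 1-[5-(methoxymethoxy)-2,2-dimethyl-2H-chromen-6-yl]ethan-1-one | CC(=O)c1ccc2c(c1OCOC)C=CC(C)(C)O2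
F2 | step 6 | 4-[(2-methylbut-3-yn-2-yl)oxy]benzaldehyde | CC(C)(C#C)Oc1ccc(C=O)cc1
F3 | step 6 | 4-[(2-methylbut-3-en-2-yl)oxy]benzaldehyde | CC(C)(C=C)Oc1ccc(C=O)cc1
F4 | step 9 | 1-{4-[(2-methylprop-2-en-1-yl)oxy]-3-(prop-2-en-1-yl)-2-{[2-(trimethylsilyl)ethoxy]methoxy}phenyl}ethan-1-one | CC(=O)c1ccc(OCC(C)=C)c(CC=C)c1OCOCC[Si](C)(C)C
F5 | step 9 | 1-(3-methyl-6-{[2-(trimethylsilyl)ethoxy]methoxy}-2,5-dihydro-1-benzoxepin-7-yl)ethan-1-one | CC(=O)c1ccc2OCC(C)=CCc2c1OCOCC[Si](C)(C)C
F6 | step 9 | 3-(3-methylbut-2-en-1-yl)-4-{[2-(trimethylsilyl)ethoxy]methoxy}benzaldehyde | CC(C)=CCc1cc(C=O)ccc1OCOCC[Si](C)(C)C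
F7 | step 9 | (2E)-1-(2,2-dimethyl-5-{[2-(trimethylsilyl)ethoxy]methoxy}-2H-chromen-6-yl)-3-[3-(3-methylbut-2-en-1-yl)-4-{[2-(trimethylsilyl)ethoxy]methoxy}phenyl]prop-2-en-1-one | CC(C)=CCc1cc(/C=C/C(=O)c2ccc3c(c2OCOCC[Si](C)(C)C)C=CC(C)(C)O3)ccc1OCOCC[Si](C)(C)C
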